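Remarks before the route

- Assumption on the chemistry: in step 2 the (S) ligand is taken to give the (3R) ester from the E-enoate; if the sense is the reverse, the mirror-image ligand is used and nothing else changes.
- Correction built into the plan: a keto ester such as 6, if made from a secondary Grignard reagent and an oxalate, would be racemic, and its stereocentre is enolisable. It therefore cannot be drawn or used as one enantiomer, and a chiral Lewis acid would have to do an unprecedented dynamic resolution. Here the centre is set by asymmetric catalysis (step 2) while its neighbour is still a CH2 group, and the ketone is unveiled only in step 4, directly before ring closure. Achiral SnCl4 and the chair transition state then relay it to C8a and C4a. No other structural inconsistency was found: the configuration of 19 leads to the (S) carbinol of 22, and the C1 epimer required is the thermodynamic one.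

Structural features

The target 22 is a 1,3-diacylglycerol: one primary oxygen carries an acetate, the other a C20 bicyclic acyl group, and the free secondary carbinol between them is the (S) stereocentre. The acyl part is a cis-fused octahydronaphthalene. Ring A (C1, C2, C3, C4, C4a, C8a) is saturated; ring B (C4a, C5, C6, C7, C8, C8a) holds the C5=C6 alkene and a 4-methylpent-3-enyl chain on C5. Four stereocentres are contiguous: C2 (methyl), C1 (carboxyl), C8a (methyl) and C4a (methyl). C4a and C8a are adjacent quaternary carbons with cis methyls; the C1 carboxyl is cis to the C8a methyl and trans to the C2 methyl. In the ring A chair that has the carboxyl and the C2 methyl equatorial, the other C1 epimer would place the carboxyl 1,3-diaxial to the C4a–C5 bond. C1 is therefore the thermodynamic epimer and can be corrected by equilibration; C2, C4a and C8a cannot. Fragile features are the glycerol esters (acyl migration, hydrolysis), the 1,5-diene made of two trisubstituted alkenes (acid-induced cyclisation) and, in any α-keto ester precursor, the enolisable centre next to the ketone. The real difficulty is the vicinal quaternary pair C4a/C8a and its relation to C2 in one absolute sense. The key step exploits the methyl on C4a next to the C5=C6 alkene whose C5 carries a CH2-linked chain. This pattern is what remains when one methyl of a C5 gem-dimethyl group migrates to a C4a cation and H6 is lost, and that cation arises when the C4a=C8a alkene of a 2,6,6-trimethylcyclohexene attacks an electrophilic C1 through C8a.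

Logic of the disconnections

22 to 21: the acetyl C–O bond on the primary glycerol oxygen is cut. The acetate is the most labile and most migration-prone group, so it is put on last. The forward step must acylate the primary hydroxyl of 21 beside the secondary one, cold and without acyl migration.

21 to 20: the two acetal C–O bonds that mask the diol are restored. This leaves a single free oxygen for the union with the acid. The forward hydrolysis must be mild enough for the 1,5-diene and must not shift the bulky acyl group from O1 to O2.

20 to 18 + 19: the ester linkage between the acyl carbon and the glycerol CH2–O is cut. This separates the chiral-pool carbinol 19 from the terpenoid acid 18 and makes the end convergent. Because the acyl carbon of 18 is crowded by C2 and the quaternary C8a, the forward step should let 18 act as the nucleophile towards activated 19.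

18 to 17: the O–CH3 bond is restored. A methyl ester is the form that survives SnCl4, SmI2, alkoxide, selenium oxidation and a sulfonyl carbanion. The forward cleavage must take place at the methyl carbon, not at the hindered carbonyl.

17 to 16, then 16 to 12 + 15: a sulfonyl group is added on the second chain carbon, and the bond between the CH2 on C5 and that carbon is cut. It is the one chain bond that an allylic halide and an allyl carbanion can make. The chain shrinks to a one-carbon handle on C5, and the five-carbon unit comes from 13 (15 to 13 + 14, S–C bond). The forward steps need α-attack of the carbanion, SN2 rather than SN2′ on 12, and removal of sulfur without moving either alkene.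

12 to 11 to 9: the C–Br and then the C–O bond on the C5 methyl carbon are removed. That methyl carries the only allylic hydrogens at the substituted end of the C5=C6 alkene, so allylic oxidation is directed to it. This reaches the hydrocarbon-level ring B that the key step delivers. The oxidation must be done before a second alkene is present.

9 to 7: a hydroxyl is added back at C1. A C1 oxygen is the footprint of a carbonyl electrophile at C1 and sets up the Prins retron. The forward step must cleave a tertiary C–O bond α to the ester reductively and then settle C1 by equilibration, which is downhill towards 9.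

7 to 6 (key disconnection): C1–C8a is cut, the C4a methyl is returned to C5 and the C4a=C8a alkene is restored. The bicycle with four stereocentres and the vicinal quaternary pair becomes a monocycle with one stereocentre, whose ring is that of 1. The forward step demands six-ring closure through C8a, methyl migration faster than any other exit from the C4a cation, and relay of the C2 configuration to C8a without enolisation.

6 to 5 to 4: the oxidation level of the carbon that becomes C1 is lowered from ketone to carbinol to CH2. The neighbouring stereocentre is then not enolisable until the last moment, and 4 is configurationally robust. The forward steps need enolate oxygenation that leaves the β-stereocentre alone and an oxidation free of base.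

4 to 3: the C–H bond at the stereocentre is removed (retro-conjugate reduction). The only stereocentre of the carbocyclic part that has to be introduced by a reagent is thus placed by catalyst control on an achiral enoate. The forward step needs a geometrically pure E-alkene and high enantioface selection.

3 to 1 + 2: the C=C bond is cut by olefination. Ring, tether and the future C2 methyl all come from 1; the two ester carbons come from 2. The forward step must favour or allow isolation of the E isomer.

Other disconnections considered

Alternative 1: The cut is C4a–C5 and C8–C8a, leading back through a cyclobutane to the ring A enone A2 and allene A3. In the forward sense, irradiation near 350 nm at low temperature would give the cis-fused methylenecyclobutane A1, whose four-membered ring is later enlarged by two carbons to ring B.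
- In favour: enone–allene photocycloaddition is an established way to join two fully substituted carbons. The four-membered ring enforces the cis relation of the two methyls, and the usual head-to-head sense puts the methylene-bearing carbon (future C5) on C4a. On precedent for forging the quaternary pair, this plan is the better of the two.
- Against: A1 is far from the target. A two-carbon ring expansion, removal of the C4 carbonyl, formation of the C5=C6 alkene and the whole side chain remain. Facial selectivity relative to C2 rests on a ring whose C1 is a readily epimerised vinylogous β-keto ester position. A2 itself needs an enantioselective synthesis.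
- Comparison: on structure, the chosen plan delivers ring B at the right oxidation level with the C5 carbon in place. On mechanism, the alternative's key step is the more secure, though its ring expansion has regiochemical uncertainty of its own. On step economy, the chosen route should be several steps shorter. The glycerol endgame would be identical, so the two are equal there.

Alternative 2: The cut is C4a–C5 and C1–C8a at once, opening both rings to the acyclic (Z)-enyne enol ether A5. In the forward sense, the cationic monovalent gold complex [(tBu)2(o-biphenyl)PAu(NCMe)]SbF6 in wet CH2Cl2 would activate the alkyne. The (Z)-dimethyl alkene would add through C4a (ring B), the C8a cation would be caught by the enol ether carbon C1 (ring A), and hydrolysis would give aldehyde A4.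
- In favour: both rings and both quaternary centres form in one catalytic step. The C5=C6 alkene and a three-carbon handle on C5 are born in place, which is better than the chosen plan, where five steps are spent on the C5 methyl. A catalytic promoter replaces stoichiometric SnCl4. Anti addition across the (Z)-alkene translates its geometry into cis methyls.
- Against: A5 requires a stereodefined tetrasubstituted alkene carrying two different chains, which is hard to make pure. The only stereocentre, C2, lies in the tether of the second closure and is remote from the first bond formation, so the relation of C4a/C8a to C2 is uncertain. The aldehyde must still be oxidised and the chain completed.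
- Comparison: on mechanism, both plans are cationic cascades of comparable boldness (equal). On structure, the chosen plan has C2 inside the chair that forms, so its relay to C8a is the more secure. On step economy, the key step is more convergent, but the linear build-up of A5 would probably cancel the gain.

Alternative 3: The cut is C1–C8a and C2–C3, ring A by [4+2], back to the (S)-silyloxy diene A7 and furan-2(5H)-one A8. In the forward sense, an endo Diels–Alder reaction on heating or with Me2AlCl would give the tricyclic cis-lactone A6 with a C4=C4a alkene. The C4a methyl would come later from cyclopropanation of that alkene and reductive ring opening. The lactone CH2–O carbon would become the C2 methyl and its carbonyl the C1 carboxyl.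
- In favour: every reaction type is well precedented. One carbinol centre relays to C1, C2 and C8a through a rigid transition state, which is better than the chosen plan on mechanistic security. The C5 oxygen is a ready handle for chain and alkene, equal to or better than allylic oxidation of a methyl.
- Against: the diene terminus C8a is fully substituted and must bond to the lactone α-carbon, so the cycloaddition would be slow and its regiochemistry is not assured. The C4a methyl arrives only after a directed cyclopropanation whose face must match C8a. Three oxygen functions must be adjusted. C1 emerges cis to the C2 substituent and must be epimerised, which is downhill as in the chosen plan (equal).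
- Comparison: on structure and step economy, the chosen plan is clearly shorter, because its key product already has both quaternary methyls and the right oxidation level. On mechanism, this alternative is the safer one.

Key step: step 5

Step 1
Reactants: 1 dihydro-β-ionone, 4-(2,6,6-trimethylcyclohex-1-en-1-yl)butan-2-one; 2 trimethyl phosphonoacetate
Product: 3 methyl (2E)-3-methyl-5-(2,6,6-trimethylcyclohex-1-en-1-yl)pent-2-enoate
Conditions: NaH, THF, 0 °C → reflux; E isomer separated by chromatography
Reagents that add atoms: none
Why: Horner–Wadsworth–Emmons olefination of a methyl ketone; the E isomer (ester trans to the larger chain) should predominate and is isolated, since alkene geometry decides the enantiomer formed in step 2.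

Step 2
Reactants: 3 methyl (2E)-3-methyl-5-(2,6,6-trimethylcyclohex-1-en-1-yl)pent-2-enoate
Product: 4 methyl (3R)-3-methyl-5-(2,6,6-trimethylcyclohex-1-en-1-yl)pentanoate
Conditions: Cu(OAc)2 (cat.), (S)-DTBM-SEGPHOS (cat.), (EtO)2MeSiH, t-BuOH, toluene, 0 °C → rt
Reagents that add atoms: none
Why: CuH-catalysed asymmetric conjugate reduction of a β,β-disubstituted enoate; the bisphosphine-bound CuH adds hydride to one enantioface of the E-alkene and so sets the stereocentre that becomes C2, while the hindered tetrasubstituted ring alkene is inert.

Step 3
Reactants: 4 methyl (3R)-3-methyl-5-(2,6,6-trimethylcyclohex-1-en-1-yl)pentanoate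
Product: 5 methyl (3R)-2-hydroxy-3-methyl-5-(2,6,6-trimethylcyclohex-1-en-1-yl)pentanoate (both C2 epimers)
Conditions: KHMDS, THF, −78 °C; then 2-(phenylsulfonyl)-3-phenyloxaziridine, −78 °C; aq. NH4Cl
Reagents that add atoms: 2-(phenylsulfonyl)-3-phenyloxaziridine, O=S(=O)(c1ccccc1)N1OC1c1ccccc1
Why: Davis oxaziridine hydroxylation of an ester enolate; deprotonation occurs only α to the ester, so the β-stereocentre is untouched, and the new carbinol centre needs no control because it is oxidised in the next step.

Step 4
Reactants: 5 methyl (3R)-2-hydroxy-3-methyl-5-(2,6,6-trimethylcyclohex-1-en-1-yl)pentanoate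
Product: 6 methyl (3R)-3-methyl-2-oxo-5-(2,6,6-trimethylcyclohex-1-en-1-yl)pentanoate
Conditions: Dess–Martin periodinane, CH2Cl2, 0 °C → rt; short silica pad, used at once
Reagents that add atoms: none
Why: Dess–Martin oxidation of an α-hydroxy ester to the α-keto ester without base, so the stereocentre becomes enolisable only now and is carried straight into the cyclisation.

Step 5
Reactants: 6 methyl (3R)-3-methyl-2-oxo-5-(2,6,6-trimethylcyclohex-1-en-1-yl)pentanoate
Product: 7 methyl (1R,2R,4aR,8aS)-1-hydroxy-2,4a,5,8a-tetramethyl-1,2,3,4,4a,7,8,8a-octahydronaphthalene-1-carboxylate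
Conditions: SnCl4 (1.1 equiv), CH2Cl2, −78 → −40 °C; aq. NaHCO3
Reagents that add atoms: none
Why: Proposed new method: SnCl4 chelates the 1,2-dicarbonyl unit of 6 and the tetrasubstituted ring alkene attacks the activated ketone carbon through its less hindered end C8a, a 6-endo Prins closure of ring A through a chair that leaves a tertiary cation at C4a (attack through C4a would have to form a spiro centre next to the gem-dimethyl carbon). Because C5 bears no hydrogen the usual concerted carbonyl-ene exit is not available, and the cation, destabilised inductively by the oxygenated C1 nearby, should be relieved by a Wagner–Meerwein shift of the C5 methyl aligned with the empty orbital, after which loss of H6 gives the C5=C6 alkene. The closest known reaction types are Lewis-acid Prins and carbonyl-ene cyclisations of unsaturated α-keto esters and the acid-induced C4-to-C5 methyl migration of 4,4-dimethyl steroid cations; their union in one operation on this substrate class has not been shown. C8a is controlled by the chair in which the C2 methyl is equatorial, since the other alkene face would set that methyl 1,3-diaxial to the C8a methyl, so the centre made in step 2 fixes the absolute sense. C4a is controlled by migration of the methyl to the lobe anti to the new C1–C8a bond, which makes the two angular methyls cis. At C1 the chelated ester is expected equatorial and the oxygen axial, but this centre is reset in step 6 and needs no control. The step needs six-ring rather than spiro closure and migration rather than loss of H4, chloride capture or lactonisation; the last three should be reversible under SnCl4 and the HCl released (reprotonation of a C4=C4a alkene, reionisation of a tertiary chloride, a methyl ester that cannot shed its alkyl group as a cation and whose carbonyl is held in the chelate), so material should funnel to 7. Low temperature and the absence of base are relied on to keep C2 from enolising before the ring closes.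

Step 6
Reactants: 7 methyl (1R,2R,4aR,8aS)-1-hydroxy-2,4a,5,8a-tetramethyl-1,2,3,4,4a,7,8,8a-octahydronaphthalene-1-carboxylate
Product: 9 methyl (1S,2R,4aR,8aR)-2,4a,5,8a-tetramethyl-1,2,3,4,4a,7,8,8a-octahydronaphthalene-1-carboxylate, via C1-epimeric ester 8 (not isolated)
Conditions: SmI2, HMPA, t-BuOH, THF, rt; then NaOMe, MeOH, 65 °C
Reagents that add atoms: none
Why: SmI2–HMPA reductive cleavage of a C–O bond α to an ester (ketyl, loss of hydroxide, protonation of the samarium enolate) is a known deoxygenation of α-hydroxy esters; whatever mixture of 8 and 9 the protonation gives, methoxide equilibration through the ester enolate should converge on 9, whose CO2Me is equatorial, trans to the C2 methyl and free of the 1,3-diaxial clash with the C4a–C5 bond that 8 suffers.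

Step 7
Reactants: 9 methyl (1S,2R,4aR,8aR)-2,4a,5,8a-tetramethyl-1,2,3,4,4a,7,8,8a-octahydronaphthalene-1-carboxylate
Product: 11 methyl (1S,2R,4aS,8aR)-5-(hydroxymethyl)-2,4a,8a-trimethyl-1,2,3,4,4a,7,8,8a-octahydronaphthalene-1-carboxylate, via enal 10 (not isolated)
Conditions: SeO2 (cat.), t-BuOOH, CH2Cl2, rt; then NaBH4, CeCl3·7H2O, MeOH, 0 °C
Reagents that add atoms: tert-butyl hydroperoxide, CC(C)(C)OO (oxygen delivered through catalytic selenium dioxide, O=[Se]=O)
Why: SeO2 allylic oxidation (ene reaction, then [2,3]-sigmatropic shift) takes place α to the more substituted alkene carbon C5, where the only allylic hydrogens are those of the methyl because C4a is quaternary; the portion over-oxidised to 10 is returned by Luche 1,2-reduction, which the hindered ester survives.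

Step 8
Reactants: 11 methyl (1S,2R,4aS,8aR)-5-(hydroxymethyl)-2,4a,8a-trimethyl-1,2,3,4,4a,7,8,8a-octahydronaphthalene-1-carboxylate
Product: 12 methyl (1S,2R,4aS,8aR)-5-(bromomethyl)-2,4a,8a-trimethyl-1,2,3,4,4a,7,8,8a-octahydronaphthalene-1-carboxylate
Conditions: CBr4, PPh3, CH2Cl2, 0 °C
Reagents that add atoms: carbon tetrabromide, BrC(Br)(Br)Br
Why: Appel bromination of a primary allylic alcohol by SN2 displacement of the alkoxyphosphonium ion under neutral conditions, which leave the alkene position and the ester unchanged.

Step 9
Reactants: 13 1-bromo-3-methylbut-2-ene; 14 sodium benzenesulfinate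
Product: 15 [(3-methylbut-2-en-1-yl)sulfonyl]benzene
Conditions: DMF, rt
Reagents that add atoms: none
Why: S-alkylation of a sulfinate salt by SN2 attack on the primary allylic bromide gives the sulfone that serves as the α-selective prenyl carbanion equivalent.

Step 10
Reactants: 12 methyl (1S,2R,4aS,8aR)-5-(bromomethyl)-2,4a,8a-trimethyl-1,2,3,4,4a,7,8,8a-octahydronaphthalene-1-carboxylate; 15 [(3-methylbut-2-en-1-yl)sulfonyl]benzene
Product: 16 methyl (1S,2R,4aR,8aR)-2,4a,8a-trimethyl-5-[4-methyl-2-(phenylsulfonyl)pent-3-en-1-yl]-1,2,3,4,4a,7,8,8a-octahydronaphthalene-1-carboxylate (both epimers at the sulfonyl carbon)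
Conditions: 15, n-BuLi, THF, −78 °C; then 12, DMPU, −78 → −20 °C
Reagents that add atoms: none
Why: Alkylation of an α-sulfonyl allyl carbanion, which reacts at the carbon next to sulfur, with a primary allylic bromide by SN2; the stabilised carbanion is too weak a base and nucleophile to disturb the hindered ester, and the new sulfonyl-bearing centre is removed in the next step.

Step 11
Reactants: 16 methyl (1S,2R,4aR,8aR)-2,4a,8a-trimethyl-5-[4-methyl-2-(phenylsulfonyl)pent-3-en-1-yl]-1,2,3,4,4a,7,8,8a-octahydronaphthalene-1-carboxylate
Product: 17 methyl (1S,2R,4aR,8aR)-2,4a,8a-trimethyl-5-(4-methylpent-3-en-1-yl)-1,2,3,4,4a,7,8,8a-octahydronaphthalene-1-carboxylate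
Conditions: Na(Hg) (6%), Na2HPO4, MeOH–THF, −20 °C
Reagents that add atoms: none
Why: Reductive desulfonylation by electron transfer; the allyl anion formed should be protonated mainly at its less substituted end, which keeps the trisubstituted alkene, and the buffered medium leaves the methyl ester intact.

Step 12
Reactants: 17 methyl (1S,2R,4aR,8aR)-2,4a,8a-trimethyl-5-(4-methylpent-3-en-1-yl)-1,2,3,4,4a,7,8,8a-octahydronaphthalene-1-carboxylate
Product: 18 (1S,2R,4aR,8aR)-2,4a,8a-trimethyl-5-(4-methylpent-3-en-1-yl)-1,2,3,4,4a,7,8,8a-octahydronaphthalene-1-carboxylic acid
Conditions: NaSEt, DMF, 100 °C; then aq. HCl to pH 3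
Reagents that add atoms: none
Why: SN2 demethylation by thiolate attacks the methyl carbon and is therefore indifferent to the crowding of the acyl carbon, where saponification would be slow; C1 is already the stable epimer, so basic conditions carry no stereochemical risk.

Step 13
Reactants: 18 (1S,2R,4aR,8aR)-2,4a,8a-trimethyl-5-(4-methylpent-3-en-1-yl)-1,2,3,4,4a,7,8,8a-octahydronaphthalene-1-carboxylic acid; 19 (R)-solketal, [(4R)-2,2-dimethyl-1,3-dioxolan-4-yl]methanol
Product: 20 [(4S)-2,2-dimethyl-1,3-dioxolan-4-yl]methyl (1S,2R,4aR,8aR)-2,4a,8a-trimethyl-5-(4-methylpent-3-en-1-yl)-1,2,3,4,4a,7,8,8a-octahydronaphthalene-1-carboxylate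
Conditions: PPh3, DIAD, THF, 0 °C → rt
Reagents that add atoms: none
Why: Mitsunobu esterification activates the primary alcohol and uses the carboxylate as nucleophile, so the hindered acyl carbon is never attacked; the dioxolane stereocentre is not involved, and its descriptor changes from R to S only through the priority rules.

Step 14
Reactants: 20 [(4S)-2,2-dimethyl-1,3-dioxolan-4-yl]methyl (1S,2R,4aR,8aR)-2,4a,8a-trimethyl-5-(4-methylpent-3-en-1-yl)-1,2,3,4,4a,7,8,8a-octahydronaphthalene-1-carboxylate
Product: 21 (2S)-2,3-dihydroxypropyl (1S,2R,4aR,8aR)-2,4a,8a-trimethyl-5-(4-methylpent-3-en-1-yl)-1,2,3,4,4a,7,8,8a-octahydronaphthalene-1-carboxylate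
Conditions: AcOH–H2O (4:1), 40 °C
Reagents that add atoms: none
Why: Mild acid hydrolysis of the isopropylidene acetal; the conditions should spare the trisubstituted alkenes, and the bulky acyl group should be slow to migrate from O1 to O2.

Step 15
Reactants: 21 (2S)-2,3-dihydroxypropyl (1S,2R,4aR,8aR)-2,4a,8a-trimethyl-5-(4-methylpent-3-en-1-yl)-1,2,3,4,4a,7,8,8a-octahydronaphthalene-1-carboxylate
Product: 22 (2S)-3-(acetyloxy)-2-hydroxypropyl (1S,2R,4aR,8aR)-2,4a,8a-trimethyl-5-(4-methylpent-3-en-1-yl)-1,2,3,4,4a,7,8,8a-octahydronaphthalene-1-carboxylate (CNP0146255.1)
Conditions: AcCl, 2,4,6-collidine, CH2Cl2, −78 °C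
Reagents that add atoms: acetyl chloride, CC(Cl)=O
Why: Selective acetylation of the primary hydroxyl of a 1,2-diol with acetyl chloride and a hindered pyridine base at low temperature; the secondary hydroxyl is flanked by two acyloxymethyl arms and reacts more slowly, and the cold, weakly basic medium disfavours acyl migration.

Compound list

1 | dihydro-β-ionone, 4-(2,6,6-trimethylcyclohex-1-en-1-yl)butan-2-one | CC(=O)CCC1=C(C)CCCC1(C)C | starting material
2 | trimethyl phosphonoacetate | COC(=O)CP(=O)(OC)OC | starting material
3 | methyl (2E)-3-methyl-5-(2,6,6-trimethylcyclohex-1-en-1-yl)pent-2-enoate | COC(=O)/C=C(\C)CCC1=C(C)CCCC1(C)C | intermediate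
4 | methyl (3R)-3-methyl-5-(2,6,6-trimethylcyclohex-1-en-1-yl)pentanoate | COC(=O)C[C@H](C)CCC1=C(C)CCCC1(C)C | intermediate
5 | methyl (3R)-2-hydroxy-3-methyl-5-(2,6,6-trimethylcyclohex-1-en-1-yl)pentanoate (both C2 epimers) | COC(=O)C(O)[C@H](C)CCC1=C(C)CCCC1(C)C | intermediate
6 | methyl (3R)-3-methyl-2-oxo-5-(2,6,6-trimethylcyclohex-1-en-1-yl)pentanoate | COC(=O)C(=O)[C@H](C)CCC1=C(C)CCCC1(C)C | intermediate
7 | methyl (1R,2R,4aR,8aS)-1-hydroxy-2,4a,5,8a-tetramethyl-1,2,3,4,4a,7,8,8a-octahydronaphthalene-1-carboxylate | COC(=O)[C@@]1(O)[C@H](C)CC[C@]2(C)C(C)=CCC[C@]12C | intermediate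
8 | methyl (1R,2R,4aR,8aR)-2,4a,5,8a-tetramethyl-1,2,3,4,4a,7,8,8a-octahydronaphthalene-1-carboxylate (C1 epimer of 9) | COC(=O)[C@@H]1[C@H](C)CC[C@]2(C)C(C)=CCC[C@]12C | intermediate (not isolated)
9 | methyl (1S,2R,4aR,8aR)-2,4a,5,8a-tetramethyl-1,2,3,4,4a,7,8,8a-octahydronaphthalene-1-carboxylate | COC(=O)[C@H]1[C@H](C)CC[C@]2(C)C(C)=CCC[C@]12C | intermediate
10 | methyl (1S,2R,4aS,8aR)-5-formyl-2,4a,8a-trimethyl-1,2,3,4,4a,7,8,8a-octahydronaphthalene-1-carboxylate | COC(=O)[C@H]1[C@H](C)CC[C@]2(C)C(C=O)=CCC[C@]12C | intermediate (not isolated)
11 | methyl (1S,2R,4aS,8aR)-5-(hydroxymethyl)-2,4a,8a-trimethyl-1,2,3,4,4a,7,8,8a-octahydronaphthalene-1-carboxylate | COC(=O)[C@H]1[C@H](C)CC[C@]2(C)C(CO)=CCC[C@]12C | intermediate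
12 | methyl (1S,2R,4aS,8aR)-5-(bromomethyl)-2,4a,8a-trimethyl-1,2,3,4,4a,7,8,8a-octahydronaphthalene-1-carboxylate | COC(=O)[C@H]1[C@H](C)CC[C@]2(C)C(CBr)=CCC[C@]12C | intermediate
13 | 1-bromo-3-methylbut-2-ene | CC(C)=CCBr | starting material
14 | sodium benzenesulfinate | [Na+].[O-]S(=O)c1ccccc1 | starting material
15 | [(3-methylbut-2-en-1-yl)sulfonyl]benzene | CC(C)=CCS(=O)(=O)c1ccccc1 | intermediate
16 | methyl (1S,2R,4aR,8aR)-2,4a,8a-trimethyl-5-[4-methyl-2-(phenylsulfonyl)pent-3-en-1-yl]-1,2,3,4,4a,7,8,8a-octahydronaphthalene-1-carboxylate (both epimers at the sulfonyl carbon) | COC(=O)[C@H]1[C@H](C)CC[C@]2(C)C(CC(C=C(C)C)S(=O)(=O)c3ccccc3)=CCC[C@]12C | intermediate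
17 | methyl (1S,2R,4aR,8aR)-2,4a,8a-trimethyl-5-(4-methylpent-3-en-1-yl)-1,2,3,4,4a,7,8,8a-octahydronaphthalene-1-carboxylate | COC(=O)[C@H]1[C@H](C)CC[C@]2(C)C(CCC=C(C)C)=CCC[C@]12C | intermediate
18 | (1S,2R,4aR,8aR)-2,4a,8a-trimethyl-5-(4-methylpent-3-en-1-yl)-1,2,3,4,4a,7,8,8a-octahydronaphthalene-1-carboxylic acid | OC(=O)[C@H]1[C@H](C)CC[C@]2(C)C(CCC=C(C)C)=CCC[C@]12C | intermediate
19 | (R)-solketal, [(4R)-2,2-dimethyl-1,3-dioxolan-4-yl]methanol | CC1(C)OC[C@@H](CO)O1 | starting material
20 | [(4S)-2,2-dimethyl-1,3-dioxolan-4-yl]methyl (1S,2R,4aR,8aR)-2,4a,8a-trimethyl-5-(4-methylpent-3-en-1-yl)-1,2,3,4,4a,7,8,8a-octahydronaphthalene-1-carboxylate | CC1(C)OC[C@@H](COC(=O)[C@H]2[C@H](C)CC[C@]3(C)C(CCC=C(C)C)=CCC[C@]23C)O1 | intermediate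
21 | (2S)-2,3-dihydroxypropyl (1S,2R,4aR,8aR)-2,4a,8a-trimethyl-5-(4-methylpent-3-en-1-yl)-1,2,3,4,4a,7,8,8a-octahydronaphthalene-1-carboxylate | OC[C@@H](COC(=O)[C@H]1[C@H](C)CC[C@]2(C)C(CCC=C(C)C)=CCC[C@]12C)O | intermediate
22 | (2S)-3-(acetyloxy)-2-hydroxypropyl (1S,2R,4aR,8aR)-2,4a,8a-trimethyl-5-(4-methylpent-3-en-1-yl)-1,2,3,4,4a,7,8,8a-octahydronaphthalene-1-carboxylate | CC(=O)OC[C@H](O)COC(=O)[C@H]1[C@H](C)CC[C@]2(C)C(CCC=C(C)C)=CCC[C@]12C | target

Step count and weak points

Total: 15 steps. Longest linear sequence: 14 steps (steps 1–8 and 10–15, from 1); step 9 is a one-step side branch.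

Step 5 (key step, new method). The C4a cation may leave the intended path before the methyl migrates, by loss of H4, capture of chloride or capture by the ester carbonyl. Ring closure through C4a to a spiro ring is the other possible diversion. Both are possible because a tertiary cation has several low-barrier exits and the migration has no precedent on this substrate.
- Fallback, from 6 back to 7: the two events are separated into reaction types that are each established. Compound 6 is closed with Me2AlCl in CH2Cl2 at −78 °C, a proton-scavenging Lewis acid under which Prins closures of unsaturated keto esters normally end at the alkene. This should give the unrearranged hydroxy ester with a C4=C4a double bond and the C5 gem-dimethyl group intact, methyl (1R,2R,8aS)-1-hydroxy-2,5,5,8a-tetramethyl-1,2,3,5,6,7,8,8a-octahydronaphthalene-1-carboxylate F1. F1 is then reionised at C4a with a Brønsted acid (TfOH, CH2Cl2, −20 °C), the setting in which 4,4-dimethyl steroid alkenes undergo methyl migration from C4 to C5, to reach 7.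
- If the migration could not be induced at all, the disconnection itself would fail and the Diels–Alder plan of Alternative 3 would replace it.

Step 4. Enolisation of the keto ester during oxidation, filtration or storage would erode the enantiomeric purity set in step 2, because the stereocentre is then α to a ketone.
- Fallback, from 18 back to 20: purity is restored downstream instead of being protected upstream. Scalemic 18 is esterified with enantiopure 19 as in step 13. The minor enantiomer then appears as the diastereomeric ester [(4S)-2,2-dimethyl-1,3-dioxolan-4-yl]methyl (1R,2S,4aS,8aS)-2,4a,8a-trimethyl-5-(4-methylpent-3-en-1-yl)-1,2,3,4,4a,7,8,8a-octahydronaphthalene-1-carboxylate F2, which is removed by chromatography or crystallisation before 20 is carried on.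

Step 6. Fragmentation of the ketyl may be slow because free hydroxide on a crowded tertiary carbon is a poor leaving group, so that the ester is reduced or starting material returns. Incomplete equilibration at the hindered C1 is the second risk.
- Fallback, from 7 back to 9: radical deoxygenation instead of electron transfer. Compound 7 is acylated with methyl chlorooxoacetate (pyridine, DMAP, CH2Cl2) to the tertiary methyl oxalate, methyl (1R,2R,4aR,8aS)-1-[(2-methoxy-2-oxoacetyl)oxy]-2,4a,5,8a-tetramethyl-1,2,3,4,4a,7,8,8a-octahydronaphthalene-1-carboxylate F3. F3 is reduced with Bu3SnH and AIBN in toluene at 110 °C (Barton-type deoxygenation through the ester-stabilised tertiary radical at C1). The resulting mixture of 8 and 9 is equilibrated with NaOMe in MeOH to 9.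

Step 7. Oxidation may occur at the ring CH2 C7 instead of the methyl, or run on to the acid, since SeO2 selectivity for a methyl on a ring alkene is rule-based and not assured.
- Fallback, from 9 back to 16: the methyl is functionalised by a base-mediated epoxide-to-allylic-alcohol sequence instead of an ene reaction. Compound 9 is epoxidised (mCPBA, NaHCO3, CH2Cl2) to the 5,6-epoxide F4. F4 is isomerised with Et2Al(2,2,6,6-tetramethylpiperidide) in toluene at 0 °C, by removal of a methyl hydrogen, to the exocyclic allylic alcohol (C5 methylidene, C6 hydroxyl) F5. F5 is converted with SOCl2 in ether, with allylic transposition, into the primary allylic chloride F6. F6 is alkylated with lithiated 15 as in step 10 to give 16.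

Step 11. Protonation of the allyl anion at its substituted end would move the side-chain alkene out of the trisubstituted position and give an inseparable isomer.
- Fallback, from 16 back to 18: hydride delivery on a π-allyl palladium species instead of electron transfer, with the ester first converted to the hydride-stable carboxylate. Compound 16 is demethylated with NaSEt in DMF as in step 12 to the sulfonyl acid F7. F7 is desulfonylated with PdCl2(dppp) (cat.) and LiBHEt3 in THF at 0 °C, which replaces the sulfonyl group by hydrogen at the carbon that carried it, to give 18.

Further compounds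

F1 | step 5 | methyl (1R,2R,8aS)-1-hydroxy-2,5,5,8a-tetramethyl-1,2,3,5,6,7,8,8a-octahydronaphthalene-1-carboxylate | COC(=O)[C@@]1(O)[C@H](C)CC=C2C(C)(C)CCC[C@]12C
F2 | step 4 | [(4S)-2,2-dimethyl-1,3-dioxolan-4-yl]methyl (1R,2S,4aS,8aS)-2,4a,8a-trimethyl-5-(4-methylpent-3-en-1-yl)-1,2,3,4,4a,7,8,8a-octahydronaphthalene-1-carboxylate (diastereomer of 20) | CC1(C)OC[C@@H](COC(=O)[C@@H]2[C@@H](C)CC[C@@]3(C)C(CCC=C(C)C)=CCC[C@@]23C)O1
F3 | step 6 | methyl (1R,2R,4aR,8aS)-1-[(2-methoxy-2-oxoacetyl)oxy]-2,4a,5,8a-tetramethyl-1,2,3,4,4a,7,8,8a-octahydronaphthalene-1-carboxylate | COC(=O)[C@@]1(OC(=O)C(=O)OC)[C@H](C)CC[C@]2(C)C(C)=CCC[C@]12C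
F4 | step 7 | 5,6-epoxide of 9, methyl 5,6-epoxy-2,4a,5,8a-tetramethyldecahydronaphthalene-1-carboxylate (C1, C2, C4a, C8a as in 9; either epoxide face) | COC(=O)[C@H]1[C@H](C)CC[C@]2(C)C3(C)OC3CC[C@]12C
F5 | step 7 | methyl 6-hydroxy-2,4a,8a-trimethyl-5-methylidenedecahydronaphthalene-1-carboxylate (C1, C2, C4a, C8a as in 9; either C6 epimer) | COC(=O)[C@H]1[C@H](C)CC[C@]2(C)C(=C)C(O)CC[C@]12C
F6 | step 7 | methyl (1S,2R,4aS,8aR)-5-(chloromethyl)-2,4a,8a-trimethyl-1,2,3,4,4a,7,8,8a-octahydronaphthalene-1-carboxylate | COC(=O)[C@H]1[C@H](C)CC[C@]2(C)C(CCl)=CCC[C@]12C
F7 | step 11 | (1S,2R,4aR,8aR)-2,4a,8a-trimethyl-5-[4-methyl-2-(phenylsulfonyl)pent-3-en-1-yl]-1,2,3,4,4a,7,8,8a-octahydronaphthalene-1-carboxylic acid (both epimers at the sulfonyl carbon) | OC(=O)[C@H]1[C@H](C)CC[C@]2(C)C(CC(C=C(C)C)S(=O)(=O)c3ccccc3)=CCC[C@]12C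
A1 | alternative 1 | cis-fused photoadduct, ethyl 1,3,6-trimethyl-7-methylidene-5-oxobicyclo[4.2.0]octane-2-carboxylate | CCOC(=O)[C@H]1[C@H](C)CC(=O)[C@]2(C)C(=C)C[C@]12C
A2 | alternative 1 | ring A enone, ethyl 2,3,6-trimethyl-4-oxocyclohex-2-ene-1-carboxylate (1,6-trans) | CCOC(=O)[C@H]1[C@H](C)CC(=O)C(C)=C1C
A3 | alternative 1 | allene (propa-1,2-diene) | C=C=C
A4 | alternative 2 | (1S,2R,4aR,8aR)-5-[3-(tert-butyldimethylsilyloxy)propyl]-2,4a,8a-trimethyl-1,2,3,4,4a,7,8,8a-octahydronaphthalene-1-carbaldehyde | O=C[C@H]1[C@H](C)CC[C@]2(C)C(CCCO[Si](C)(C)C(C)(C)C)=CCC[C@]12C
A5 | alternative 2 | acyclic (Z)-enyne enol ether, tert-butyl{[(8Z,12R)-14-methoxy-8,9,12-trimethyltetradeca-8,13-dien-4-yn-1-yl]oxy}dimethylsilane (structure inferred from the bonds formed) | COC=C[C@H](C)CC/C(C)=C(C)\CCC#CCCCO[Si](C)(C)C(C)(C)C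
A6 | alternative 3 | tricyclic cis-fused γ-lactone Diels–Alder adduct with C4=C4a alkene and C5 silyl ether | O=C1OC[C@@H]2CC=C3[C@@H](O[Si](C)(C)C(C)(C)C)CCC[C@]3(C)[C@H]12
A7 | alternative 3 | tert-butyl{[(1S)-2-ethenyl-3-methylcyclohex-2-en-1-yl]oxy}dimethylsilane | C=CC1=C(C)CCC[C@@H]1O[Si](C)(C)C(C)(C)C
A8 | alternative 3 | furan-2(5H)-one | O=C1OCC=C1
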